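At 8.0 min you read the target in two flasks, south-west and west. Most of that number is simply substrate that has reacted, so I reckon only the correction.

| setting | Monday's | Thursday's | south-west | west |
|---|---|---|---|---|
| substrate | 2 mM | 2 mM | 1.2 mM | 2.0 mM |
| coupling partner | 2.6 mM (fed, over 20 s) | 2.6 mM (fed, over 20 s) | 2.60 mM | 2.60 mM (fed, over 20 s) |
| transfer agent | 0.60 mM | 1.2 mM | 0.600 mM | 0.600 mM |
| initiator | 27 µM | 40 µM | 40 µM | 40 µM |
| remark | run made earlier | run made earlier | everything together at the start |  |
| time |  |  | 8.0 min | 8.0 min |

| run | time / min | target / % | substrate / % |
|---|---|---|---|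
| Monday's | 0.333 | 5.2 | 94.0 |
| Monday's | 1.00 | 24.8 | 74.3 |
| Monday's | 2.00 | 45.6 | 53.8 |
| Monday's | 3.00 | 58.9 | 39.0 |
| Thursday's | 0.667 | 12.2 | 87.0 |
| Thursday's | 1.33 | 25.8 | 74.0 |
| Thursday's | 2.00 | 35.6 | 63.4 |
| Thursday's | 3.00 | 47.1 | 51.0 |

(readings scatter by 0.3 percentage points)

- which of the two ends with the higher amount of target, in percent of the substrate charged ("neither" if they lie within 2 percentage points) (south-west / west / neither)
- target at the end, in percent of the substrate charged, south-west
- target at the end, in percent of the substrate charged, west



Monday's run seems to disagree with itself. The gap, charge minus target minus substrate, is 13.3% of the reacted substrate at 0.333 min but 3.44% at 3.00 min. Yet a gap joins two readings, so its scatter is 0.42 percentage points. That is 7.07% of the early reacted amount and 0.696% of the late one, so the early share says little. Weigh by reacted substrate and pool the last readings of both runs: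

gaps: 2.1 points + 1.9 points

reacted: 61.0% + 49.0%

gaps / reacted = 3.64%

Call this the loss share: the part of reacted substrate that these readings don't show as target. If the substrate has reacted completely by 8.0 min, I reckon target at 96.4% in both flasks. South-west's all-at-once addition is untested, so carrying the share there is my assumption, and I say neither.

The forecast, seeing “a slow loss”, gave neither, with 89% for south-west and 91% for west, both below my 96.4%.

The flasks give neither: 98.1% in south-west and 97.3% in west.

    transfer agent + first chain carrier → side product + idle radical (kL = 1.50 × 10⁵ /M/s)
    2 second chain carrier → ended chains A (k = 9.00 × 10⁶ /M/s)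
    initiator → 2 initiating radical (k = 0.00350 /s)
    substrate + initiating radical → capped initiator + first chain carrier (k = 4.60 × 10⁷ /M/s)
    coupling partner + first chain carrier → target + second chain carrier (k = 2.30 × 10⁶ /M/s)
    substrate + second chain carrier → by-product + first chain carrier (k = 3.60 × 10⁶ /M/s)
    2 idle radical → ended radicals (k = 1.00 × 10⁹ /M/s)
    2 first chain carrier → ended chains B (k = 1.60 × 10⁸ /M/s)

At 8.00 min substrate stands at 0% in west, and the loss there is 2.70% against the carried 3.64%. At 0.642 min in south-west, first chain carrier goes to coupling partner 52 times as fast as to transfer agent (a selectivity factor), a split of 1.88% to the side product at that moment; at 8.00 min south-west holds 1.93% side product.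

South-west's neighbour with 2.4 mM of transfer agent keeps 20.1% substrate, so the loss share gives 77.0% target; computed, it holds 74.5%, with 5.42% side product.

The earlier runs and the new flask are calculated for substances that don't exist; the scatter is artificial.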